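The flask held 1.10 of L for each part of D and Z together, so L stood only just above D and Z, which are the limiting reagent here, and the two run down side by side.

| flask | D | Z | L | G | remark | time |
|---|---|---|---|---|---|---|
| eta | 0.15 M | 0.15 M | 0.17 M | 1.5 mM | run made earlier |  |
| alpha | 0.15 M | 0.15 M | 0.25 M | 1.5 mM | run made earlier |  |
| flask | 0.15 M | 0.15 M | 0.330 M | 1.5 mM |  | 10 d |

| run | time / d | E / % | J / % |
|---|---|---|---|
| eta | 1.04 | 9 | 4 |
| eta | 1.67 | 17 | 4 |
| eta | 2.00 | 20 | 11 |
| eta | 3.00 | 22 | 5 |
| eta | 5.00 | 26 | 11 |
| eta | 8.00 | 33 | 14 |
| eta | 12.0 | 34 | 13 |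
| alpha | 1.67 | 21 | 5 |
| alpha | 3.00 | 27 | 12 |
| alpha | 5.00 | 38 | 16 |
| alpha | 6.00 | 40 | 16 |
| alpha | 8.00 | 44 | 22 |
| alpha | 10.0 | 46 | 15 |
| alpha | 12.0 | 48 | 16 |

(scatter of a reading: 2 percentage points)

- E and J together, in percent of the D and Z charged together, at 10 d
- excess of E over J in the product at 10 d
- whether the exchange between D and Z keeps pace with the reaction: how far the product's excess at 10 d gets from its value without exchange to its value with instant exchange (above 80% keeps pace, below 20% hardly takes part, else lags behind)

- X is single-handed; D and Z are mirror images of each other, charged as a racemate, each of them at the stated concentration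
- the earlier runs were read with a standard deviation of 2 percentage points
- an excess is the difference of the two amounts in percent of their sum
- an excess is below zero if the other one leads

I reckoned with one rate for the pair: what reacts per day is a constant K times D and Z together times L, with G at the same charge in each run. That treats D and Z as one pool kept equal by their exchange, which was my assumption.

Each turn takes one L and one of D or Z, so the gap, L charged minus D and Z charged (0.300 M), stays the same through a run. The gap joins the start of a run to its end. If r is the share of L left divided by the share of D and Z left, then: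

r = exp(gap × K × t)

share of D and Z left = gap / (r × L charged − D and Z charged)

The last 3 alpha readings average 63.7% product at 10.0 d, with a gap of −0.0500 M. Solved for K, this gives:

K = ln(r) / (gap × t) = 0.863 M⁻¹ d⁻¹

This is the pair constant, a second-order rate constant for this charge of G.

For the flask the gap is 0.0300 M, so r = 1.30. The share left is 23.5%, and I expected 76.5% product.

The forecast gave 75% (68% to 81%), an excess of 46% (36% to 54%), and "keeps pace", adding: “The data only moderately discriminate, so exchange probably keeps pace”. My figure lies inside its range.

The flask gave 77.1% with an excess of 42.4%, and the verdict on the exchange is keeps pace, at 87% of the way, not far above the 80% mark. Net, up to 10 d, 16.1% of the D and Z charged ran from Z to D. At 5.00 d the pair constant gives 60.3%, and the flask stood at 61.8%.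

    G ⇌ X (K = 10.0, k = 0.411 h⁻¹)
    L + X + Z → X + J (k = 27.1 M⁻² h⁻¹)
    L + X + D → X + E (k = 72.4 M⁻² h⁻¹)
    D ⇌ Z (k = 0.0429 h⁻¹)
    2 X ⇌ Q (K = 640 M⁻¹, k = 20.0 M⁻¹ h⁻¹)

With L at 0.13 M the gap turns to −0.170 M, and the same two lines with the pair constant give 37.0%. That neighbour flask gave 37.5%, with 13.5% of its L left.

(All runs were computed on assumed constants.)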